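## Structural features

The target is made of two ring systems joined by one single bond: a 4-methoxyisoindolin-1-one (benzene fused to a γ-lactam; C1 carbonyl, N2, C3, C3a, C4–C7, C7a) and a 2-hydroxy-4-methyl-6-oxocyclohexa-1,3-diene ring (C1'–C6') that carries two prenyl chains on the quaternary carbon C5'; C3 is bonded to C1'. C3 is the only stereocentre (S); C5' bears two identical chains and is not stereogenic, so no stereocentres stand next to each other. The carbocycle is an enolised cyclic β-diketone, that is a dearomatised, gem-diprenylated orcinol, and it is acidic, easily O-alkylated and easily oxidised. The two trisubstituted alkenes exclude hydrogenation and strong protic or Lewis acids late in the route. C3 is benzylic, bound to nitrogen and to the central carbon of the vinylogous acid, so its C3–N bond can ionise (retro-Mannich or quinone-methide pathway) under hot acid or base, with loss of configuration. The real difficulty is twofold: to set this crowded centre, flanked by the C4 methoxy group and two oxygenated ortho positions, as one enantiomer, and to create the quaternary C5' by a dearomatising double alkylation at one ring carbon only. The key step uses the fact that C3a and C7a are neighbouring ring carbons bearing C3 and C1, with the methoxy group on C4 next to C3a. That is the pattern 3-methoxybenzyne takes up in a regioselective vicinal difunctionalisation, while the dienone ring is carried through as an aromatic 2,6-dioxygenated 4-methylphenyl group.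

## Logic of the disconnections

21 back to 19 (through 20). A carboxyl carbon is added in thought to C3'; in the forward sense the O–allyl bond and the C3'–carboxyl bond are the ones cut. C3' and C5' are both nucleophilic in the aromatic precursor, so C3' must be occupied while C5' is alkylated. The forward step must then remove the allyl and carboxyl groups under near-neutral conditions that spare two prenyl groups, an acidic enol and the labile C3–N bond.

19 back to 17 (through 18). Both bonds from C5' to the prenyl methylene carbons are cut. This restores the aromatic ring, removes the quaternary carbon and lets the phenol's own nucleophilicity do the work. The forward step must deliver two C-alkylations at the same carbon, the second against loss of aromaticity, and must prefer carbon over oxygen.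

17 back to 15 (through 16). The O–allyl bond and then the C3'–carboxyl bond are cut. In 15 the two free ring positions are equivalent by rotation about C3–C1', so the carboxylation has no regiochemical question. The forward carboxylation must be mild enough for C3, and the esterification must touch only the carboxylate.

15 back to 12 (through 14 and 13). The lactam carbonyl is traced to a tert-butylamidine carbon, the phenols to MOM ethers and N2–H to the N-sulfinyl group. The skeleton is not simplified, but the product of a three-component coupling is revealed, with every protecting and activating group acid-labile. The forward step must hydrolyse a hindered amidinium ion without ionising C3–N.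

12 back to 6, 7 and 8 (through 11, 10 and 9). Three bonds are cut: C7a–C1, C3a–C3 and N2–C1. This is the largest single gain: the lactam ring, the C3 stereocentre and the 1,2,3-substitution pattern of the arene all come from one operation. The forward step demands regioselective addition to an unsymmetrical aryne, capture of a hindered aryl anion by a doubly ortho-substituted imine, and face selection by the sulfinyl group.

6 back to 4 and 5. The C=N bond is cut, separating the auxiliary from the aldehyde. The forward condensation must cope with an aldehyde flanked by two ortho substituents and must leave sulfur untouched.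

4 back to 2 (through 3), and 2 back to 1. The aryl–formyl bond and the two O–MOM bonds are cut, arriving at a commercial symmetric phenol. The forward lithiation must take place between the two oxygen substituents only, which the MOM groups secure.

## Other disconnections considered

Alternative 1: The cut goes through the benzene ring of the isoindolinone: C3a–C7a, C4–C5 and C6–C7 are removed. This leaves the achiral triyne amide A1 (a propiolamide whose nitrogen sits on a carbon bearing two methoxyethynyl arms) and ethyne A2. In the forward direction a cationic monovalent rhodium catalyst with a chiral bisphosphine would join the propiolamide alkyne, one of the two enantiotopic ynol ether arms and A2 in a [2+2+2] cycloaddition. This would give A3, closing the benzene and lactam rings together and setting C3 by desymmetrisation.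
- In its favour: the stereocentre would come from a catalyst, not a stoichiometric auxiliary, which is better than the chosen plan on that point. The C4 methoxy group is placed by the tether with no regiochemical question, which is equal to the aryne solution. The surviving ynol ether arm is a handle for further ring construction.
- Against it here: A1 is a doubly propargylic amide with two acid- and water-sensitive ynol ethers and would need several steps. Three different alkynes must combine in one defined way while A2 can trimerise or both arms can react. A desymmetrisation of this kind on ynol ethers would be new.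
- Comparison: structurally A3 holds only C1' and C2' of the carbocycle, so the whole dienone ring with its quaternary carbon remains to be built, whereas the chosen plan carries that ring as an arene from 1. Mechanistically both plans rest on one unproven stereoselective event. In step economy the alternative is longer, because the second ring needs a further annulation such as that of alternative 3.

Alternative 2: The cut removes both bonds from C5' to the prenyl methylene carbons and leaves the aromatic allyl ester A4. The forward key step is a twofold C-alkylation of the phenolate of A4 with a prenyl halide at C5', which dearomatises the ring to A5 without closing a ring. Deallylation and loss of CO2 then give the target.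
- In its favour: it is the biosynthesis-like way to the gem-diprenyl dienone, and the ester blocks C3' so that both groups must enter at C5'. On this point it is the equal of the chosen plan because it is the same reaction: A4 and A5 have the structures of 17 and 19, and steps 8 and 9 are this disconnection.
- Against it as the strategy-defining step: it forms no ring and does not address C3. The isoindolinone, the crowded C3–C1' bond and the absolute configuration would need a separate solution, for instance an enantioselective aza-Friedel–Crafts reaction of an orsellinate with an N-acyliminium precursor. Its site selectivity between the two free ring positions and its enantiocontrol next to two hydroxyl groups are uncertain.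
- Comparison: such an assembly would bring the ester in with the arene and save the late carboxylation and esterification, which is better in step count. The chosen plan pays two steps for an unambiguous connectivity and an auxiliary-defined centre. Mechanistically the two are complementary: the aryne coupling builds lactam and stereocentre, the diprenylation builds the quaternary carbon.

Alternative 3: The cut takes the carbocycle apart at C1'–C6' and C2'–C3' and leaves the ynol ether A3 and the cyclobutenone A6 (3-methyl-4,4-diprenylcyclobutenone). On heating, A6 should open to a vinylketene, which adds to the ynol ether in a [2+2] cycloaddition (C6' to the alkyne carbon on C3, C3' to the oxygen-bearing carbon). A 4π opening of the new cyclobutenone and a 6π closure re-form C5'–C6' and give the methyl ether A7. This is a benzannulation of the Danheiser type that stops at the dienone because C5' is quaternary; mild hydrolysis of the vinylogous ester would give the target.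
- In its favour: the quaternary carbon is in place before the ring forms, so neither the C- versus O-alkylation problem nor a blocking group arises, which is better than the chosen plan on that point. The polarity of the ynol ether fixes the regiochemistry, and the coupling is convergent.
- Against it here: the vinylketene carries two prenyl alkenes within reach, so intramolecular [2+2] or ene reactions compete. The thermal conditions act on a C3 centre that is propargylic, benzylic and bound to nitrogen. A6 needs a multistep synthesis, and A3 must first be made as one enantiomer, for which alternative 1 is the only direct route.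
- Comparison: structurally the ring is built from nothing where the chosen plan unveils it from an arene. Mechanistically it is a pericyclic cascade against an ionic dearomatisation, each with one selectivity risk. In step economy it is clearly longer. It ends with the same kind of mild unmasking of the vinylogous acid, which is equal.

Key step: step 4

Assumption: the aryl anion formed in step 4 has no coordinating metal and is taken to add through an open transition state, anti to the tert-butyl group of the s-cis sulfinyl imine; on that model the (S)-sulfinyl group leads to 3S and the (R)-sulfinyl group to 3R, so sulfinamide 5 is used as its (S) enantiomer.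

## Route

Step 1
Reactants: 1 orcinol
Product: 2 1,3-bis(methoxymethoxy)-5-methylbenzene
Conditions: MOMCl, iPr2NEt, CH2Cl2, 0 °C to rt
Reagents that add atoms: chloromethyl methyl ether (MOMCl), COCCl
Why: Williamson-type O-alkylation of both phenols with the chloromethyl ether under amine base; the MOM ethers direct the lithiation of step 2, are small enough for the hindered imine of step 4 and fall to the acid of step 5.

Step 2
Reactants: 2 1,3-bis(methoxymethoxy)-5-methylbenzene
Product: 4 2,6-bis(methoxymethoxy)-4-methylbenzaldehyde, via aryllithium 3 (not isolated)
Conditions: n-BuLi, TMEDA, THF, 0 °C; DMF, 0 °C to rt; aq. NH4Cl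
Reagents that add atoms: N,N-dimethylformamide, CN(C)C=O
Why: Directed ortho-metalation: the ring position between the two MOM ethers is deprotonated selectively through the cooperative coordinating and inductive effect of both acetal oxygens, and aryllithium 3 is formylated by DMF.

Step 3
Reactants: 4 2,6-bis(methoxymethoxy)-4-methylbenzaldehyde; 5 (S)-2-methylpropane-2-sulfinamide
Product: 6 (S,E)-N-[2,6-bis(methoxymethoxy)-4-methylbenzylidene]-2-methylpropane-2-sulfinamide
Conditions: Ti(OEt)4, THF, 60 °C
Reagents that add atoms: none
Why: Ti(OEt)4-mediated condensation of an aldehyde with tert-butanesulfinamide to the N-sulfinyl imine; the Lewis acid activates the doubly ortho-substituted aldehyde and binds the water, the E isomer is the only one expected for an aldimine, and sulfur is not involved and keeps its configuration.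

Step 4
Reactants: 6 (S,E)-N-[2,6-bis(methoxymethoxy)-4-methylbenzylidene]-2-methylpropane-2-sulfinamide; 7 3-methoxy-2-(trimethylsilyl)phenyl trifluoromethanesulfonate; 8 tert-butyl isocyanide
Product: 12 (3S)-3-[2,6-bis(methoxymethoxy)-4-methylphenyl]-1-(tert-butylimino)-2-[(S)-tert-butylsulfinyl]-4-methoxyisoindoline, via 3-methoxybenzyne 9 (not isolated), via nitrilium aryl anion zwitterion 10 (not isolated), via open-chain sulfinamide anion 11 (not isolated)
Conditions: KF, 18-crown-6, THF, 0 °C to rt (7 added slowly)
Reagents that add atoms: none
Why: Proposed new method: fluoride removes the silyl group of 7 and triflate leaves to give aryne 9; the isocyanide carbon of 8 adds at the aryne carbon meta to the methoxy group, because the negative charge then sits ortho to the inductively withdrawing oxygen, giving zwitterion 10 (C7a–C1 formed). The aryl anion of 10 adds to the imine carbon of 6 (C3a–C3), and the sulfinamide nitrogen of 11 closes on the nitrilium carbon in a 5-exo-dig mode (N2–C1), which makes the five-membered ring. The closest known reaction type is the three-component coupling of arynes, isocyanides and N-sulfonyl aldimines to 1-iminoisoindolines; an N-sulfinyl imine as third component, auxiliary control in it and an imine with two ortho substituents are not established. C3 is set in the C3a–C3 bond formation: potassium is held by the crown ether, so an open transition state is expected in which the s-cis sulfinyl imine is attacked anti to the tert-butyl group, which for the (S)-sulfinyl group is the Si face and corresponds to 3S. The step needs regioselectivity on the aryne, secured by the methoxy group next to the triple bond; chemoselectivity for the isocyanide as first nucleophile, secured by its higher nucleophilicity than that of the sulfinyl imine and by slow addition of 7; and facial selectivity, secured by the auxiliary. MOM ethers, sulfinyl group and amidine are inert to KF and 18-crown-6 in THF.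

Step 5
Reactants: 12 (3S)-3-[2,6-bis(methoxymethoxy)-4-methylphenyl]-1-(tert-butylimino)-2-[(S)-tert-butylsulfinyl]-4-methoxyisoindoline
Product: 15 (3S)-3-(2,6-dihydroxy-4-methylphenyl)-4-methoxyisoindolin-1-one, via N-H amidine 13 (not isolated), via phenolic amidine 14 (not isolated)
Conditions: HCl (4 M in dioxane), MeOH, 0 °C to rt; then H2O, 60 °C; NaHCO3 work-up
Reagents that add atoms: water, O
Why: Acidolysis followed by amidine hydrolysis: HCl in methanol transfers the sulfinyl group to the solvent and cleaves both MOM acetals, and water then adds to the amidinium carbon of 14 and expels tert-butylamine to give the lactam. No bond to C3 is made or broken, and the temperature is kept moderate so that the benzylic C3–N bond does not ionise; the aryl methyl ether and the lactam are stable to these conditions.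

Step 6
Reactants: 15 (3S)-3-(2,6-dihydroxy-4-methylphenyl)-4-methoxyisoindolin-1-one
Product: 16 2,4-dihydroxy-3-[(1S)-7-methoxy-3-oxo-2,3-dihydro-1H-isoindol-1-yl]-6-methylbenzoic acid
Conditions: DBU, CO2 (1 atm), MeCN, 30 °C; cold dilute HCl work-up
Reagents that add atoms: carbon dioxide, O=C=O
Why: Kolbe–Schmitt-type carboxylation of a resorcinol with CO2 at atmospheric pressure and an amidine base: the two free ring positions C3' and C5' are equivalent by rotation about C3–C1', each ortho to one hydroxyl and para to the other, so one acid results and the carboxylate deactivates the ring towards a second carboxylation. The low temperature is chosen to keep the C3–N bond from ionising.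

Step 7
Reactants: 16 2,4-dihydroxy-3-[(1S)-7-methoxy-3-oxo-2,3-dihydro-1H-isoindol-1-yl]-6-methylbenzoic acid
Product: 17 prop-2-en-1-yl 2,4-dihydroxy-3-[(1S)-7-methoxy-3-oxo-2,3-dihydro-1H-isoindol-1-yl]-6-methylbenzoate
Conditions: allyl bromide, KHCO3, DMF, rt
Reagents that add atoms: allyl bromide, C=CCBr
Why: SN2 alkylation of the carboxylate: bicarbonate ionises only the carboxylic acid, not the hydrogen-bonded phenols or the lactam N–H, so the allyl group goes to the carboxyl oxygen.

Step 8
Reactants: 17 prop-2-en-1-yl 2,4-dihydroxy-3-[(1S)-7-methoxy-3-oxo-2,3-dihydro-1H-isoindol-1-yl]-6-methylbenzoate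
Product: 19 prop-2-en-1-yl 6-hydroxy-5-[(1S)-7-methoxy-3-oxo-2,3-dihydro-1H-isoindol-1-yl]-2-methyl-3,3-bis(3-methylbut-2-en-1-yl)-4-oxocyclohexa-1,5-diene-1-carboxylate, via monoprenyl phenol 18 (not isolated)
Conditions: prenyl bromide, aq. KOH, 0 °C; then dilute HCl
Reagents that add atoms: prenyl bromide (1-bromo-3-methylbut-2-ene), CC(C)=CCBr
Why: Alkylative dearomatisation of a phenolate, the reaction type by which acylphloroglucinols are gem-diprenylated: the first prenyl group enters at the only free ring carbon C5' to give 18, and the second enters at the same carbon because C3' carries the ester and C1' the bulky lactam substituent. Water solvates the phenolate oxygens and so favours C- over O-alkylation, and the cold, dilute base leaves the hindered allyl ester and the lactam intact. C5' receives two identical groups, so no new stereocentre is formed and C3 is not touched.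

Step 9
Reactants: 19 prop-2-en-1-yl 6-hydroxy-5-[(1S)-7-methoxy-3-oxo-2,3-dihydro-1H-isoindol-1-yl]-2-methyl-3,3-bis(3-methylbut-2-en-1-yl)-4-oxocyclohexa-1,5-diene-1-carboxylate
Product: 21 (3S)-3-[2-hydroxy-4-methyl-5,5-bis(3-methylbut-2-en-1-yl)-6-oxocyclohexa-1,3-dien-1-yl]-4-methoxyisoindolin-1-one, via dienone carboxylic acid 20 (not isolated)
Conditions: Pd(PPh3)4 (cat.), morpholine, THF, rt, then 50 °C
Reagents that add atoms: none
Why: Tsuji–Trost-type deallylation followed by decarboxylation: zerovalent palladium ionises the allyl ester and morpholine takes up the allyl group, leaving acid 20. Its carboxyl group sits on the α-carbon of an enone with a β-methyl group and should be lost on gentle warming through the deconjugated exo-methylene β-keto acid tautomer, as in the classical decarboxylation of 2-carboxy-3-methylcyclohexenones. The prenyl groups, the enol and C3 are not affected by these near-neutral conditions.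

## Compound list

1 | orcinol (5-methylbenzene-1,3-diol) | Cc1cc(O)cc(O)c1 | starting material
2 | 1,3-bis(methoxymethoxy)-5-methylbenzene | Cc1cc(OCOC)cc(OCOC)c1 | intermediate
3 | [2,6-bis(methoxymethoxy)-4-methylphenyl]lithium | [Li]c1c(OCOC)cc(C)cc1OCOC | intermediate (not isolated)
4 | 2,6-bis(methoxymethoxy)-4-methylbenzaldehyde | Cc1cc(OCOC)c(C=O)c(OCOC)c1 | intermediate
5 | (S)-2-methylpropane-2-sulfinamide | CC(C)(C)[S@](=O)N | starting material
6 | (S,E)-N-[2,6-bis(methoxymethoxy)-4-methylbenzylidene]-2-methylpropane-2-sulfinamide | Cc1cc(OCOC)c(/C=N/[S@@](=O)C(C)(C)C)c(OCOC)c1 | intermediate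
7 | 3-methoxy-2-(trimethylsilyl)phenyl trifluoromethanesulfonate | COc1cccc(OS(=O)(=O)C(F)(F)F)c1[Si](C)(C)C | starting material
8 | tert-butyl isocyanide | CC(C)(C)[N+]#[C-] | starting material
9 | 3-methoxybenzyne | COC1=CC=CC#C1 | intermediate (not isolated)
10 | 2-(N-tert-butylnitrilio)-6-methoxyphenyl anion (zwitterion) | COc1cccc(C#[N+]C(C)(C)C)[c-]1 | intermediate (not isolated)
11 | open-chain adduct: (S)-carbon, N-sulfinyl amide anion and N-tert-butylnitrilium on the same arene | COc1cccc(C#[N+]C(C)(C)C)c1[C@@H](c1c(OCOC)cc(C)cc1OCOC)[N-][S@@](=O)C(C)(C)C | intermediate (not isolated)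
12 | (3S)-3-[2,6-bis(methoxymethoxy)-4-methylphenyl]-1-(tert-butylimino)-2-[(S)-tert-butylsulfinyl]-4-methoxyisoindoline (exocyclic C=N drawn E; its geometry is of no consequence) | COc1cccc2c1[C@@H](c1c(OCOC)cc(C)cc1OCOC)N([S@@](=O)C(C)(C)C)/C2=N/C(C)(C)C | intermediate
13 | (3S)-3-[2,6-bis(methoxymethoxy)-4-methylphenyl]-1-(tert-butylimino)-4-methoxyisoindoline (present as its hydrochloride) | COc1cccc2c1[C@@H](c1c(OCOC)cc(C)cc1OCOC)NC2=NC(C)(C)C | intermediate (not isolated)
14 | (3S)-1-(tert-butylimino)-3-(2,6-dihydroxy-4-methylphenyl)-4-methoxyisoindoline (present as its hydrochloride) | COc1cccc2c1[C@@H](c1c(O)cc(C)cc1O)NC2=NC(C)(C)C | intermediate (not isolated)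
15 | (3S)-3-(2,6-dihydroxy-4-methylphenyl)-4-methoxyisoindolin-1-one | COc1cccc2c1[C@@H](c1c(O)cc(C)cc1O)NC2=O | intermediate
16 | 2,4-dihydroxy-3-[(1S)-7-methoxy-3-oxo-2,3-dihydro-1H-isoindol-1-yl]-6-methylbenzoic acid | COc1cccc2c1[C@@H](c1c(O)c(C(=O)O)c(C)cc1O)NC2=O | intermediate
17 | prop-2-en-1-yl 2,4-dihydroxy-3-[(1S)-7-methoxy-3-oxo-2,3-dihydro-1H-isoindol-1-yl]-6-methylbenzoate | COc1cccc2c1[C@@H](c1c(O)c(C(=O)OCC=C)c(C)cc1O)NC2=O | intermediate
18 | prop-2-en-1-yl 2,4-dihydroxy-3-[(1S)-7-methoxy-3-oxo-2,3-dihydro-1H-isoindol-1-yl]-6-methyl-5-(3-methylbut-2-en-1-yl)benzoate | COc1cccc2c1[C@@H](c1c(O)c(C(=O)OCC=C)c(C)c(CC=C(C)C)c1O)NC2=O | intermediate (not isolated)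
19 | prop-2-en-1-yl 6-hydroxy-5-[(1S)-7-methoxy-3-oxo-2,3-dihydro-1H-isoindol-1-yl]-2-methyl-3,3-bis(3-methylbut-2-en-1-yl)-4-oxocyclohexa-1,5-diene-1-carboxylate | COc1cccc2c1[C@@H](C1=C(O)C(C(=O)OCC=C)=C(C)C(CC=C(C)C)(CC=C(C)C)C1=O)NC2=O | intermediate
20 | 6-hydroxy-5-[(1S)-7-methoxy-3-oxo-2,3-dihydro-1H-isoindol-1-yl]-2-methyl-3,3-bis(3-methylbut-2-en-1-yl)-4-oxocyclohexa-1,5-diene-1-carboxylic acid | COc1cccc2c1[C@@H](C1=C(O)C(C(=O)O)=C(C)C(CC=C(C)C)(CC=C(C)C)C1=O)NC2=O | intermediate (not isolated)
21 | (3S)-3-[2-hydroxy-4-methyl-5,5-bis(3-methylbut-2-en-1-yl)-6-oxocyclohexa-1,3-dien-1-yl]-4-methoxyisoindolin-1-one | COc1cccc2c1[C@@H](C1=C(O)C=C(C)C(CC=C(C)C)(CC=C(C)C)C1=O)NC2=O | target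

## Step count and least certain steps

Total step count: 9. Longest linear sequence: 9 steps, from 1 to 21 (5, 7 and 8 are bought and enter at steps 3 and 4).

Step 4 (key step). Two processes may defeat it. First, the hindered aryl anion of 10 may be protonated or may add to a second aryne or isocyanide faster than it reaches the doubly ortho-substituted, electron-rich imine. Second, face selection may be weak or opposite to the open model. The fallback uses known chemistry and a chelating metal, for which the other antipode of the auxiliary is the matched one. It sets out from 4 and returns at 15. Aldehyde 4 would be condensed (Ti(OEt)4, THF) with (R)-2-methylpropane-2-sulfinamide F1 to give the (R,E)-sulfinyl imine F2. Methyl 2-iodo-3-methoxybenzoate F3 would be converted by iodine–magnesium exchange (iPrMgCl·LiCl, THF, −40 °C) into [2-methoxy-6-(methoxycarbonyl)phenyl]magnesium chloride F4. Addition of F4 to F2 in a CH2Cl2-rich medium at −40 °C, through the magnesium-chelated six-membered transition state, should give the (S)-configured sulfinamide ester F5. HCl in MeOH would then remove the sulfinyl and MOM groups, and on neutralisation (Et3N, MeOH, 40 °C) the free amine should close onto the methyl ester to give 15. This also bypasses the amidine hydrolysis of step 5.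

Step 5. The amidinium ion of 14 may hydrolyse too slowly, so that forcing is needed, and under hot acid the C3–N bond may ionise reversibly with erosion of configuration; the tetrahedral intermediate may also open the ring instead of releasing tert-butylamine. The fallback activates the amidine by acylation while the phenols are still protected. It sets out from 12 and returns at 15. Brief treatment of 12 with HCl in MeOH at 0 °C and basic work-up should give 13, now isolated. Boc2O and DMAP in MeCN would give tert-butyl (1S)-1-[2,6-bis(methoxymethoxy)-4-methylphenyl]-3-(tert-butylimino)-7-methoxyisoindoline-2-carboxylate F6. This N-acyl amidine should hydrolyse at room temperature in aqueous oxalic acid and THF to tert-butyl (1S)-1-[2,6-bis(methoxymethoxy)-4-methylphenyl]-7-methoxy-3-oxoisoindoline-2-carboxylate F7. HCl in MeOH at room temperature would then remove the Boc and MOM groups to give 15.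

Step 6. Carboxylation under such mild conditions may stop at low conversion, and the electron-rich acid may lose CO2 again on acidic work-up. The fallback introduces the carbon as an aldehyde and oxidises it. It sets out from 15 and returns at 16. Vilsmeier–Haack formylation (POCl3, DMF, MeCN, 0 °C, aqueous hydrolysis) should give 2,4-dihydroxy-3-[(1S)-7-methoxy-3-oxo-2,3-dihydro-1H-isoindol-1-yl]-6-methylbenzaldehyde F8. Pinnick oxidation (NaClO2, NaH2PO4, 2-methyl-2-butene in excess as chlorine scavenger, t-BuOH and water) would give 16.

Step 8. O-prenylation, a stalled second alkylation at the crowded C5', attack at C1' and slow saponification of the allyl ester are the processes to fear. The fallback uses the smaller allyl group and turns it into prenyl afterwards. It sets out from 17 and returns at 21. Allyl bromide and aqueous KOH at 0 °C should give prop-2-en-1-yl 6-hydroxy-5-[(1S)-7-methoxy-3-oxo-2,3-dihydro-1H-isoindol-1-yl]-2-methyl-4-oxo-3,3-di(prop-2-en-1-yl)cyclohexa-1,5-diene-1-carboxylate F9. Pd(PPh3)4 and morpholine, then warming, would give (3S)-3-[2-hydroxy-4-methyl-6-oxo-5,5-di(prop-2-en-1-yl)cyclohexa-1,3-dien-1-yl]-4-methoxyisoindolin-1-one F10. Cross-metathesis of both allyl groups with 2-methyl-2-butene (second-generation Grubbs catalyst, (H2IMes)(PCy3)Cl2Ru=CHPh, 40 °C) would give 21.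

Step 9. The decarboxylation may stall because the carboxyl group of 20 sits on an sp2 carbon and must first reach the deconjugated tautomer; the heat then needed may start the retro-Mannich erosion of C3, and the π-allyl palladium species may be captured by the acidic enolate instead of morpholine. The fallback replaces the carboxyl blocking group by iodine. It sets out from 15 and returns at 21. Mono-iodination (N-iodosuccinimide, MeCN, −20 °C) should give (3S)-3-(2,6-dihydroxy-3-iodo-4-methylphenyl)-4-methoxyisoindolin-1-one F11. Prenyl bromide and aqueous KOH at 0 °C would give (3S)-3-[2-hydroxy-3-iodo-4-methyl-5,5-bis(3-methylbut-2-en-1-yl)-6-oxocyclohexa-1,3-dien-1-yl]-4-methoxyisoindolin-1-one F12. Palladium-catalysed hydrodeiodination of this α-iodoenone (Pd(PPh3)4, Bu3SnH, THF, rt) would give 21.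

## Further compounds

F1 | step 4 | (R)-2-methylpropane-2-sulfinamide | CC(C)(C)[S@@](=O)N
F2 | step 4 | (R,E)-N-[2,6-bis(methoxymethoxy)-4-methylbenzylidene]-2-methylpropane-2-sulfinamide | Cc1cc(OCOC)c(/C=N/[S@](=O)C(C)(C)C)c(OCOC)c1
F3 | step 4 | methyl 2-iodo-3-methoxybenzoate | COC(=O)c1cccc(OC)c1I
F4 | step 4 | [2-methoxy-6-(methoxycarbonyl)phenyl]magnesium chloride | COC(=O)c1cccc(OC)c1[Mg]Cl
F5 | step 4 | methyl 2-[(S)-[2,6-bis(methoxymethoxy)-4-methylphenyl]{[(R)-tert-butylsulfinyl]amino}methyl]-3-methoxybenzoate | COC(=O)c1cccc(OC)c1[C@@H](c1c(OCOC)cc(C)cc1OCOC)N[S@](=O)C(C)(C)C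
F6 | step 5 | tert-butyl (1S)-1-[2,6-bis(methoxymethoxy)-4-methylphenyl]-3-(tert-butylimino)-7-methoxyisoindoline-2-carboxylate | COc1cccc2c1[C@@H](c1c(OCOC)cc(C)cc1OCOC)N(C(=O)OC(C)(C)C)C2=NC(C)(C)C
F7 | step 5 | tert-butyl (1S)-1-[2,6-bis(methoxymethoxy)-4-methylphenyl]-7-methoxy-3-oxoisoindoline-2-carboxylate | COc1cccc2c1[C@@H](c1c(OCOC)cc(C)cc1OCOC)N(C(=O)OC(C)(C)C)C2=O
F8 | step 6 | 2,4-dihydroxy-3-[(1S)-7-methoxy-3-oxo-2,3-dihydro-1H-isoindol-1-yl]-6-methylbenzaldehyde | COc1cccc2c1[C@@H](c1c(O)c(C=O)c(C)cc1O)NC2=O
F9 | step 8 | prop-2-en-1-yl 6-hydroxy-5-[(1S)-7-methoxy-3-oxo-2,3-dihydro-1H-isoindol-1-yl]-2-methyl-4-oxo-3,3-di(prop-2-en-1-yl)cyclohexa-1,5-diene-1-carboxylate | COc1cccc2c1[C@@H](C1=C(O)C(C(=O)OCC=C)=C(C)C(CC=C)(CC=C)C1=O)NC2=O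
F10 | step 8 | (3S)-3-[2-hydroxy-4-methyl-6-oxo-5,5-di(prop-2-en-1-yl)cyclohexa-1,3-dien-1-yl]-4-methoxyisoindolin-1-one | COc1cccc2c1[C@@H](C1=C(O)C=C(C)C(CC=C)(CC=C)C1=O)NC2=O
F11 | step 9 | (3S)-3-(2,6-dihydroxy-3-iodo-4-methylphenyl)-4-methoxyisoindolin-1-one | COc1cccc2c1[C@@H](c1c(O)c(I)c(C)cc1O)NC2=O
F12 | step 9 | (3S)-3-[2-hydroxy-3-iodo-4-methyl-5,5-bis(3-methylbut-2-en-1-yl)-6-oxocyclohexa-1,3-dien-1-yl]-4-methoxyisoindolin-1-one | COc1cccc2c1[C@@H](C1=C(O)C(I)=C(C)C(CC=C(C)C)(CC=C(C)C)C1=O)NC2=O
A1 | alternative 1 | N-(1,5-dimethoxypenta-1,4-diyn-3-yl)prop-2-ynamide | C#CC(=O)NC(C#COC)C#COC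
A2 | alternative 1 | ethyne | C#C
A3 | alternative 1 | (3R)-4-methoxy-3-(methoxyethynyl)isoindolin-1-one | COc1cccc2c1[C@@H](C#COC)NC2=O
A4 | alternative 2 | prop-2-en-1-yl 2,4-dihydroxy-3-[(1S)-7-methoxy-3-oxo-2,3-dihydro-1H-isoindol-1-yl]-6-methylbenzoate | COc1cccc2c1[C@@H](c1c(O)c(C(=O)OCC=C)c(C)cc1O)NC2=O
A5 | alternative 2 | prop-2-en-1-yl 6-hydroxy-5-[(1S)-7-methoxy-3-oxo-2,3-dihydro-1H-isoindol-1-yl]-2-methyl-3,3-bis(3-methylbut-2-en-1-yl)-4-oxocyclohexa-1,5-diene-1-carboxylate | COc1cccc2c1[C@@H](C1=C(O)C(C(=O)OCC=C)=C(C)C(CC=C(C)C)(CC=C(C)C)C1=O)NC2=O
A6 | alternative 3 | 3-methyl-4,4-bis(3-methylbut-2-en-1-yl)cyclobut-2-en-1-one | O=C1C=C(C)C1(CC=C(C)C)CC=C(C)C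
A7 | alternative 3 | (3S)-4-methoxy-3-[2-methoxy-4-methyl-5,5-bis(3-methylbut-2-en-1-yl)-6-oxocyclohexa-1,3-dien-1-yl]isoindolin-1-one | COc1cccc2c1[C@@H](C1=C(OC)C=C(C)C(CC=C(C)C)(CC=C(C)C)C1=O)NC2=O
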